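The pentamer is cut at its two outer methylene bridges into a tris(butyrylphloroglucinol) core (rings B, C, D) and two butyrylfilicinic acid units (rings A, E). The plan rests on ring C, where the butanoyl-bearing carbon is the neighbour of a hydroxyl-bearing carbon, the former flanked by a second oxygenated carbon and the latter by a CH2-aryl carbon. A fully substituted ring C aryne, released by fluoride from an ortho-silyl aryl triflate that already carries both 2,4,6-trimethoxybenzyl arms, takes up butyric acid and forms the aryl–O and aryl–C(=O) bonds in one operation. Bromine is installed on 3,5-dimethoxyphenol before benzylation, so the arms can only enter the two remaining positions.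

Key step: step 5

Remark: the target has no stereocentres and rings A and E are drawn in the enol tautomer of the given structure; the three oxygens of ring C are 1,3,5, so triflate 8 is named 3,5-dimethoxy-2,4-dibenzyl-6-silyl; partly converted species of the twofold steps 3, 6 and 7 are isomer mixtures and are not numbered, whereas the single mono-adduct of step 10 is.

Step 1
Reactants: 1 3,5-dimethoxyphenol
Product: 2 2-bromo-3,5-dimethoxyphenol
Conditions: NBS (1.0 equiv), i-Pr2NH (cat.), CH2Cl2, −78 → 0 °C
Reagents that add atoms: N-bromosuccinimide, O=C1CCC(=O)N1Br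
Why: Secondary-amine-catalysed NBS bromination of a phenol is ortho-selective because the N-bromoamine is delivered through a hydrogen bond to the OH group, the two ortho positions of 1 are equivalent, and one equivalent at low temperature should limit para- and dibromination.

Step 2
Reactants: 3 2,4,6-trimethoxybenzaldehyde
Product: 4 2,4,6-trimethoxybenzyl alcohol
Conditions: NaBH4, MeOH–THF, 0 °C
Reagents that add atoms: none
Why: Borohydride reduction of an aromatic aldehyde gives the benzyl alcohol, which is kept free of acid and used at once because it ionises easily.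

Step 3
Reactants: 2 2-bromo-3,5-dimethoxyphenol; 4 2,4,6-trimethoxybenzyl alcohol (2.2 equiv)
Product: 5 2-bromo-3,5-dimethoxy-4,6-bis(2,4,6-trimethoxybenzyl)phenol
Conditions: p-TsOH·H2O (10 mol %), HFIP–CH2Cl2, 0 °C → rt, slow addition of 4
Reagents that add atoms: none
Why: Twofold Friedel–Crafts benzylation, in which catalytic acid in HFIP ionises 4 to the strongly stabilised 2,4,6-trimethoxybenzyl cation and this is captured at the only two free ring carbons of 2, each ortho or para to all three oxygen substituents, so that no regioisomer can arise.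

Step 4
Reactants: 5 2-bromo-3,5-dimethoxy-4,6-bis(2,4,6-trimethoxybenzyl)phenol
Product: 8 3,5-dimethoxy-2,4-bis(2,4,6-trimethoxybenzyl)-6-(trimethylsilyl)phenyl trifluoromethanesulfonate, via trimethylsilyl ether 6 (not isolated), via lithium phenoxide 7 (not isolated)
Conditions: HMDS, THF, 70 °C, then evaporate; n-BuLi, THF, −78 °C; Tf2O, −78 → 0 °C
Reagents that add atoms: hexamethyldisilazane, C[Si](C)(C)N[Si](C)(C)C; trifluoromethanesulfonic anhydride, O=S(=O)(OS(=O)(=O)C(F)(F)F)C(F)(F)F
Why: This is the standard route from ortho-bromophenols to ortho-silyl aryl triflates, namely O-silylation, bromine–lithium exchange that at −78 °C is far faster than deprotonation of the diarylmethane CH2 groups, 1,3-shift of silicon from oxygen to the aryl carbanion (retro-Brook rearrangement) and O-triflation of the resulting lithium phenoxide.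

Step 5
Reactants: 8 3,5-dimethoxy-2,4-bis(2,4,6-trimethoxybenzyl)-6-(trimethylsilyl)phenyl trifluoromethanesulfonate; 9 butyric acid (1.5 equiv)
Product: 11 1-[2-hydroxy-4,6-dimethoxy-3,5-bis(2,4,6-trimethoxybenzyl)phenyl]butan-1-one, via aryne 10 (not isolated)
Conditions: CsF (5 equiv), THF, 125 °C, sealed tube
Reagents that add atoms: none
Why: Proposed new method: fluoride attacks silicon of 8 and triflate leaves to give aryne 10; butyrate, formed in the flask from 9 and CsF, adds through oxygen to the aryne carbon that lies next to the CH2Ar-bearing carbon, and the aryl anion so formed next to the methoxy-bearing carbon attacks the ester carbonyl through a four-membered transition state, so that the acyl group moves from oxygen to carbon (anionic Fries-type shift) and the phenoxide is released. The closest known reaction type is the CsF-mediated insertion of arynes from ortho-silyl aryl triflates into the C–O bond of carboxylic acids to give ortho-hydroxyaryl ketones, which has not been shown on a fully substituted aryne flanked on both sides. No ring is closed and no stereocentre is formed. The selectivity needed is oxygen to the bridge side and acyl to the methoxy side; it is secured by the methoxy group beside one aryne carbon, which inductively stabilises negative charge developing on that carbon and distorts the triple bond so that the far carbon is the more electrophilic, whereas the other neighbour is only an alkyl group. Excess fluoride holds the acid as CsO2CPr (cesium butyrate), and the hot, poorly solvating medium should favour acyl transfer over protonation of the aryl anion, while the high butyrate concentration is meant to outrun capture of the aryne by a methoxy oxygen of the neighbouring benzyl arm.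

Step 6
Reactants: 11 1-[2-hydroxy-4,6-dimethoxy-3,5-bis(2,4,6-trimethoxybenzyl)phenyl]butan-1-one
Product: 12 1-[3,5-bis(3-butanoyl-2,4,6-trimethoxybenzyl)-2-hydroxy-4,6-dimethoxyphenyl]butan-1-one
Conditions: PrCOCl (2.4 equiv), TiCl4 (4 equiv), CH2Cl2, −78 → 0 °C
Reagents that add atoms: butanoyl chloride, CCCC(=O)Cl
Why: Friedel–Crafts acylation, in which each trimethoxyphenyl ring offers two equivalent free positions activated by three methoxy groups and is deactivated after one acylation, ring C has no free position, and TiCl4 holds the hydrogen-bonded phenol of ring C as a chelate so that it is not O-acylated.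

Step 7
Reactants: 12 1-[3,5-bis(3-butanoyl-2,4,6-trimethoxybenzyl)-2-hydroxy-4,6-dimethoxyphenyl]butan-1-one
Product: 13 1-[3,5-bis(3-butanoyl-2,4,6-trihydroxybenzyl)-2,4,6-trihydroxyphenyl]butan-1-one
Conditions: BBr3 (excess), CH2Cl2, −78 °C → rt; MeOH, H2O
Reagents that add atoms: none
Why: BBr3 cleaves all eight aryl methyl ethers (coordination to oxygen, bromide attack on methyl), helped by chelation to the ortho carbonyl groups, and the acyl group now present on every ring lowers the tendency of the methylene bridges to break under acid.

Step 8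
Reactants: 14 1-(2,4,6-trihydroxyphenyl)butan-1-one
Product: 15 2-butanoyl-3,5-dihydroxy-4,4-dimethylcyclohexa-2,5-dien-1-one (butyrylfilicinic acid)
Conditions: NaOMe (4 equiv), MeI (2.2 equiv), MeOH, 0 °C → rt; aq. HCl
Reagents that add atoms: iodomethane, CI
Why: Dearomatising gem-C-methylation of an acylphloroglucinol, in which the phloroglucinol polyanion is methylated twice at the same ring carbon because the mono-methylated enolate remains nucleophilic there, gives the acylfilicinic acid skeleton.

Step 9
Reactants: 15 2-butanoyl-3,5-dihydroxy-4,4-dimethylcyclohexa-2,5-dien-1-one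
Product: 16 2-butanoyl-6-[(dimethylamino)methyl]-3,5-dihydroxy-4,4-dimethylcyclohexa-2,5-dien-1-one
Conditions: Me2NCH2NMe2 (1.1 equiv), CH2Cl2, 0 °C → rt
Reagents that add atoms: bis(dimethylamino)methane, CN(C)CN(C)C
Why: Mannich aminomethylation, in which the acidic enol 15 protonates the aminal to release the iminium ion and this is taken up by the only free ring carbon (C6), leaving no free carbon for self-condensation.

Step 10
Reactants: 13 1-[3,5-bis(3-butanoyl-2,4,6-trihydroxybenzyl)-2,4,6-trihydroxyphenyl]butan-1-one; 16 2-butanoyl-6-[(dimethylamino)methyl]-3,5-dihydroxy-4,4-dimethylcyclohexa-2,5-dien-1-one (2.4 equiv)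
Product: 19 target CNP0188003.0 (rings A to E), via methylene triketone 17 (not isolated), via mono-adduct 18 (not isolated)
Conditions: NaOAc, MeCN–THF, 60 °C, Ar; dilute aq. HCl work-up
Reagents that add atoms: none
Why: Elimination–addition (retro-Mannich then Michael addition), in which 16 loses dimethylamine on warming to give the methylene triketone 17, an ortho-quinone-methide-like acceptor that is attacked by the single free ring carbon of ring B and then of ring D, the established way of joining filicinic acid and acylphloroglucinol units through a CH2 bridge.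

Compound list
1 | 3,5-dimethoxyphenol | COc1cc(O)cc(OC)c1 | starting material
2 | 2-bromo-3,5-dimethoxyphenol | COc1cc(O)c(Br)c(OC)c1 | intermediate
3 | 2,4,6-trimethoxybenzaldehyde | COc1cc(OC)c(C=O)c(OC)c1 | starting material
4 | 2,4,6-trimethoxybenzyl alcohol | COc1cc(OC)c(CO)c(OC)c1 | intermediate
5 | 2-bromo-3,5-dimethoxy-4,6-bis(2,4,6-trimethoxybenzyl)phenol | Oc1c(Br)c(OC)c(Cc2c(OC)cc(OC)cc2OC)c(OC)c1Cc1c(OC)cc(OC)cc1OC | intermediate
6 | [2-bromo-3,5-dimethoxy-4,6-bis(2,4,6-trimethoxybenzyl)phenoxy]trimethylsilane | C[Si](C)(C)Oc1c(Br)c(OC)c(Cc2c(OC)cc(OC)cc2OC)c(OC)c1Cc1c(OC)cc(OC)cc1OC | intermediate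
7 | lithium 3,5-dimethoxy-2,4-bis(2,4,6-trimethoxybenzyl)-6-(trimethylsilyl)phenoxide | [Li+].[O-]c1c([Si](C)(C)C)c(OC)c(Cc2c(OC)cc(OC)cc2OC)c(OC)c1Cc1c(OC)cc(OC)cc1OC | intermediate
8 | 3,5-dimethoxy-2,4-bis(2,4,6-trimethoxybenzyl)-6-(trimethylsilyl)phenyl trifluoromethanesulfonate | C[Si](C)(C)c1c(OC)c(Cc2c(OC)cc(OC)cc2OC)c(OC)c(Cc2c(OC)cc(OC)cc2OC)c1OS(=O)(=O)C(F)(F)F | intermediate
9 | butyric acid | CCCC(=O)O | starting material
10 | 3,5-dimethoxy-4,6-bis(2,4,6-trimethoxybenzyl)-1,2-didehydrobenzene (ring C aryne) | COC1=C(Cc2c(OC)cc(OC)cc2OC)C(OC)=C(Cc2c(OC)cc(OC)cc2OC)C#C1 | intermediate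
11 | 1-[2-hydroxy-4,6-dimethoxy-3,5-bis(2,4,6-trimethoxybenzyl)phenyl]butan-1-one | CCCC(=O)c1c(OC)c(Cc2c(OC)cc(OC)cc2OC)c(OC)c(Cc2c(OC)cc(OC)cc2OC)c1O | intermediate
12 | 1-[3,5-bis(3-butanoyl-2,4,6-trimethoxybenzyl)-2-hydroxy-4,6-dimethoxyphenyl]butan-1-one | CCCC(=O)c1c(OC)c(Cc2c(OC)cc(OC)c(C(=O)CCC)c2OC)c(OC)c(Cc2c(OC)cc(OC)c(C(=O)CCC)c2OC)c1O | intermediate
13 | 1-[3,5-bis(3-butanoyl-2,4,6-trihydroxybenzyl)-2,4,6-trihydroxyphenyl]butan-1-one | CCCC(=O)c1c(O)c(Cc2c(O)cc(O)c(C(=O)CCC)c2O)c(O)c(Cc2c(O)cc(O)c(C(=O)CCC)c2O)c1O | intermediate
14 | 1-(2,4,6-trihydroxyphenyl)butan-1-one | CCCC(=O)c1c(O)cc(O)cc1O | starting material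
15 | 2-butanoyl-3,5-dihydroxy-4,4-dimethylcyclohexa-2,5-dien-1-one (butyrylfilicinic acid) | CCCC(=O)C1=C(O)C(C)(C)C(O)=CC1=O | intermediate
16 | 2-butanoyl-6-[(dimethylamino)methyl]-3,5-dihydroxy-4,4-dimethylcyclohexa-2,5-dien-1-one | CCCC(=O)C1=C(O)C(C)(C)C(O)=C(CN(C)C)C1=O | intermediate
17 | 2-butanoyl-3-hydroxy-4,4-dimethyl-6-methylidenecyclohex-2-ene-1,5-dione | CCCC(=O)C1=C(O)C(C)(C)C(=O)C(=C)C1=O | intermediate
18 | mono-adduct: 13 carrying on the free carbon of one outer ring a (5-butanoyl-2,4-dihydroxy-3,3-dimethyl-6-oxocyclohexa-1,4-dien-1-yl)methyl group | CCCC(=O)C1=C(O)C(C)(C)C(O)=C(Cc2c(O)c(Cc3c(O)c(Cc4c(O)cc(O)c(C(=O)CCC)c4O)c(O)c(C(=O)CCC)c3O)c(O)c(C(=O)CCC)c2O)C1=O | intermediate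
19 | CNP0188003.0: 13 carrying on the free carbon of each outer ring a (5-butanoyl-2,4-dihydroxy-3,3-dimethyl-6-oxocyclohexa-1,4-dien-1-yl)methyl group | CCCC(=O)C1=C(O)C(C)(C)C(O)=C(Cc2c(O)c(Cc3c(O)c(Cc4c(O)c(CC5=C(O)C(C)(C)C(O)=C(C(=O)CCC)C5=O)c(O)c(C(=O)CCC)c4O)c(O)c(C(=O)CCC)c3O)c(O)c(C(=O)CCC)c2O)C1=O | target

Total step count: 10. Longest linear sequence: 7 steps (steps 1, 3, 4, 5, 6, 7, 10, from 3,5-dimethoxyphenol).

Steps most likely to fail

Step 5. The aryl anion may be protonated before the acyl group shifts, giving plain O-arylation. Butyrate may add at the wrong aryne carbon. A methoxy oxygen of the adjacent benzyl arm may capture the aryne intramolecularly. The acyl shift into a doubly flanked position may be slow. The fallback uses known chemistry, sets out from bromophenol 5 (replacing steps 4 and 5) and comes back at 11. Compound 5 is O-acylated with butyric anhydride, DMAP (cat.) and pyridine to give 2-bromo-3,5-dimethoxy-4,6-bis(2,4,6-trimethoxybenzyl)phenyl butanoate F1. Treatment of this ester with s-BuLi in THF–Et2O at −100 °C brings about bromine–lithium exchange, and the aryllithium takes the acyl group from the neighbouring oxygen. This is the halogen–metal-exchange-initiated anionic ortho-Fries rearrangement of ortho-bromoaryl esters, and it should give 11 after protonation, with the same placement of hydroxyl and butanoyl groups.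

Step 10. The second alkylation may stall on the poorly soluble polyphenol. Amine and heat may cause exchange of methylene bridges between rings (retro-Michael and retro-Friedel–Crafts scrambling). The polyphenol may degrade oxidatively. The fallback reverses the roles of the partners, sets out from 13 and comes back at 19. Compound 13 is aminomethylated at the free carbon of rings B and D with bis(dimethylamino)methane to give 1-{3,5-bis[3-butanoyl-5-(dimethylaminomethyl)-2,4,6-trihydroxybenzyl]-2,4,6-trihydroxyphenyl}butan-1-one F2. Heating this bis-Mannich base with an excess of butyrylfilicinic acid 15 in dioxane at about 90 °C under argon releases dimethylamine. The ortho-quinone methides formed on rings B and D are captured by the nucleophilic C6 of 15, which should give 19 without the need for 16.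

Step 3. Alcohol 4 may condense with itself with loss of formaldehyde. The second benzylation may remain incomplete at the more hindered carbon. Acid may transfer benzyl groups between rings. The fallback moves the electrophilic carbon onto ring C, sets out from 2 and comes back at 5. Compound 2 is hydroxymethylated at both free ring carbons with aqueous formaldehyde and NaOH at 0 °C (Lederer–Manasse reaction) to give 2-bromo-4,6-bis(hydroxymethyl)-3,5-dimethoxyphenol F3. Its benzylic cations, generated with catalytic p-TsOH in HFIP, are captured by an excess of 1,3,5-trimethoxybenzene, which cannot condense with itself, and this should give 5.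

Further compounds
F1 | step 5 | 2-bromo-3,5-dimethoxy-4,6-bis(2,4,6-trimethoxybenzyl)phenyl butanoate | CCCC(=O)Oc1c(Br)c(OC)c(Cc2c(OC)cc(OC)cc2OC)c(OC)c1Cc1c(OC)cc(OC)cc1OC
F2 | step 10 | 1-{3,5-bis[3-butanoyl-5-(dimethylaminomethyl)-2,4,6-trihydroxybenzyl]-2,4,6-trihydroxyphenyl}butan-1-one | CCCC(=O)c1c(O)c(Cc2c(O)c(CN(C)C)c(O)c(C(=O)CCC)c2O)c(O)c(Cc2c(O)c(CN(C)C)c(O)c(C(=O)CCC)c2O)c1O
F3 | step 3 | 2-bromo-4,6-bis(hydroxymethyl)-3,5-dimethoxyphenol | Oc1c(Br)c(OC)c(CO)c(OC)c1CO
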